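**The choice.** You have to decide how much incoming ligand to charge, so ask what each extra portion buys in complex with one exchanged at the end of the run.

| flask | starting complex | incoming ligand | remark | time |
|---|---|---|---|---|
| green | 0.50 M | 0.20 M | run made earlier |  |
| ochre | 0.50 M | 1.2 M | run made earlier |  |
| south | 0.50 M | 0.400 M |  | 8.0 h |
| east | 0.50 M | 1.00 M |  | 8.0 h |
| north-east | 0.50 M | 1.50 M |  | 8.0 h |

- green (time / h: complex with one exchanged / %, starting complex / %): 1.50: 14.3, 68.4; 3.00: 13.8, 70.2; 5.00: 13.4, 71.4; 6.00: 12.4, 72.4; 8.00: 11.2, 73.8
- ochre (time / h: complex with one exchanged / %, starting complex / %): 0.667: 36.4, 16.6; 2.00: 30.8, 20.9; 4.00: 27.8, 27.1; 6.00: 24.9, 34.0; 8.00: 23.9, 40.3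

(standard deviation of a reading: 0.5 percentage points)

* final complex with one exchanged, as a percentage of the starting complex charged, for each flask in turn (south, east, north-east)

- steps under discussion: starting complex + incoming ligand <-> leaving ligand + complex with one exchanged; complex with one exchanged + incoming ligand <-> leaving ligand + complex with two exchanged; complex with one exchanged <-> isomer of the product; incoming ligand -> decomposed reagent

**Rate first.** Work in powers of ten. The first step as written runs in proportion to the incoming ligand, so going from green to ochre lifts the starting rate by 0.778 decades. At the first readings, 1.50 h in green and 0.667 h in ochre, the gap in complex with one exchanged is 0.406 decades. These readings fall short of the starting rates by a factor of 2.36, which I read as exchange reaching its balance. At 8.00 h the gap reads 0.329 decades, a further factor of 1.19, while the readings of starting complex climb back in both runs.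

**Dose order.** Define the dose order, an apparent order at fixed time and fixed charge of starting complex, as decades of final reading gained per decade of dose, which green and ochre put at 0.423. Scaling green's final 11.2% by it, I get 15.0% for south, 22.1% for east and 26.3% for north-east.

**The forecast.** It gives 17.5%, 22.5% and 25%: “Product therefore rises only weakly with dose, since excess ligand decomposes.” For south it stands higher than my line, and for north-east lower.

**The outcome.** South gives 17.1%, east 22.5% and north-east 24.2%, so the forecast holds within its margins.

    starting complex + incoming ligand ⇌ leaving ligand + complex with one exchanged (K = 1.50, k = 0.00250 /M/s)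
    complex with one exchanged + incoming ligand ⇌ leaving ligand + complex with two exchanged (K = 0.580, k = 9.80 × 10⁻⁵ /M/s)
    complex with one exchanged ⇌ isomer of the product (K = 1.20, k = 0.00110 /s)
    incoming ligand → decomposed reagent (k = 7.90 × 10⁻⁵ /s)

**The turn.** In south, complex with one exchanged was made 3.29 times faster than it was used up at 0.0734 h, each step taken net, but at 8.00 h its making ran at 0.563 of its using up, so the south value asked for was falling. From green to south the dose order reads 0.610, and from east to north-east it reads 0.180.

The data are calculated on assumed constants; scatter was added.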